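Retrosynthetic cuts, in order: (a) lactone Cα–CH2(ring B), (b) lactone Cβ–CH2(ring C), (c) C2–C3 of the dihydrobenzofuran, (d) C7''–C8'' of the diol side chain on ring B.
Enabling feature: C2 of the dihydrobenzofuran is a benzylic ether CH (bonded to O1 and ring D). C3 is bonded to ring C at C3a and carries a CH2OH that can be carried as an ester. A ring C aryl(ester)carbene leaves exactly this pattern when it inserts into the ring C–O–CH2–ring D group five atoms away.
Forward, part 1: 5-bromovanillin is etherified with the ring D benzyl alcohol and homologated to one aryl acetate, which is used twice. As its diazo ester it closes the dihydrobenzofuran (first ring). As its free acid it becomes ring B, where the same benzyl group serves as phenol protection.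
Forward, part 2: the ring C benzyl bromide alkylates a chiral succinyl imide and is carried on to the β-benzyl lactone (second ring). The ring A/B bromide then alkylates the lactone enolate, and mild acid followed by hydrogenolysis unmasks the target.
Stereochemistry: C2 comes from the chiral dirhodium carboxylate and C3 from equilibration to trans. Cβ comes from an (R)-oxazolidinone alkylation and Cα from attack anti to the β-substituent. C7'' and C8'' come from an (S)-oxazolidinone anti-aldol.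

Key step: step 7

Labels: ring A = guaiacyl ring on carbinol C7''. Ring B = arene of the lactone α-benzyl group. Ring C = benzo ring of the dihydrobenzofuran. Ring D = guaiacyl ring on C2. C8'' = CH on ring B and C9'' = its CH2OH. BMB = 4-benzyloxy-3-methoxybenzyl, BMP = 4-benzyloxy-3-methoxyphenyl, Tr = triphenylmethyl, TIPS = triisopropylsilyl.
Assumption 1: the sense of induction of the dirhodium catalyst is carried over from unsubstituted 2-(benzyloxy)phenyl diazoacetates, where ligands of S configuration lead to 2R, so the R-configured catalyst is used for 2S.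
Assumption 2: the MgCl2-catalysed anti-aldol is taken to react through the chelated Z-enolate, that is on the same enolate face as imide alkylation, so the (S)-auxiliary gives 8''S.

Step 1
Reactants: 1 5-bromovanillin; 2 4-benzyloxy-3-methoxybenzyl alcohol
Product: 3 3-bromo-4-(BMB-oxy)-5-methoxybenzaldehyde
Conditions: PPh3, DIAD, THF, 0 → 23 °C
Reagents that add atoms: none
Why: Mitsunobu etherification, in which the acidic phenol of 1 is O-alkylated by the activated primary benzylic alcohol under neutral conditions that leave the aldehyde and the aryl bromide alone.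

Step 2
Reactants: 3 3-bromo-4-(BMB-oxy)-5-methoxybenzaldehyde
Product: 4 [3-bromo-4-(BMB-oxy)-5-methoxyphenyl]methanol
Conditions: NaBH4, MeOH/THF, 0 °C
Reagents that add atoms: none
Why: Borohydride reduction of an aromatic aldehyde, to which the aryl bromide and the benzylic ethers are inert.

Step 3
Reactants: 4 [3-bromo-4-(BMB-oxy)-5-methoxyphenyl]methanol
Product: 5 {[3-bromo-4-(BMB-oxy)-5-methoxyphenyl]methoxy}triisopropylsilane
Conditions: TIPSCl, imidazole, DMF, 23 °C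
Reagents that add atoms: chlorotriisopropylsilane, CC(C)[Si](Cl)(C(C)C)C(C)C
Why: Silyl ether formation, with TIPS chosen because a benzylic TIPS ether should survive phosphate base, hot wet DMSO, DBU and hydride, where a smaller silyl group would be lost.

Step 4
Reactants: 5 {[3-bromo-4-(BMB-oxy)-5-methoxyphenyl]methoxy}triisopropylsilane; 6 dimethyl malonate
Product: 7 dimethyl 2-[2-(BMB-oxy)-3-methoxy-5-(TIPS-oxymethyl)phenyl]malonate
Conditions: Pd(OAc)2 (cat.), t-Bu3P·HBF4 (cat.), K3PO4, toluene, 100 °C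
Reagents that add atoms: none
Why: Palladium-catalysed α-arylation of a malonate, in which the bulky electron-rich phosphine allows oxidative addition into the electron-rich ortho-alkoxy aryl bromide and the mild phosphate base spares all ethers.

Step 5
Reactants: 7 dimethyl 2-[2-(BMB-oxy)-3-methoxy-5-(TIPS-oxymethyl)phenyl]malonate
Product: 8 methyl 2-[2-(BMB-oxy)-3-methoxy-5-(TIPS-oxymethyl)phenyl]acetate
Conditions: LiCl, H2O, DMSO, 140 °C
Reagents that add atoms: none
Why: Krapcho dealkoxycarbonylation, which is especially easy for aryl malonates because the departing carbanion is benzylic and ester-stabilised.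

Step 6
Reactants: 8 methyl 2-[2-(BMB-oxy)-3-methoxy-5-(TIPS-oxymethyl)phenyl]acetate
Product: 9 methyl 2-diazo-2-[2-(BMB-oxy)-3-methoxy-5-(TIPS-oxymethyl)phenyl]acetate
Conditions: p-ABSA, DBU, MeCN, 0 → 23 °C
Reagents that add atoms: 4-acetamidobenzenesulfonyl azide, CC(=O)Nc1ccc(cc1)S(=O)(=O)N=[N+]=[N-]
Why: Regitz diazo transfer onto an aryl acetate, whose α-CH2 is acidic enough for DBU.

Step 7
Reactants: 9 methyl 2-diazo-2-[2-(BMB-oxy)-3-methoxy-5-(TIPS-oxymethyl)phenyl]acetate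
Product: 11 methyl (2S,3S)-trans-2-(BMP)-7-methoxy-5-(TIPS-oxymethyl)-2,3-dihydrobenzofuran-3-carboxylate, via cis ester 10 (not isolated)
Conditions: Rh2(R-PTTL)4 [dirhodium tetrakis(N-phthaloyl-(R)-tert-leucinate)] (1 mol %), toluene, −60 °C; then DBU, 23 °C
Reagents that add atoms: none
Why: Rh2(R-PTTL)4 expels N2 from 9, and the resulting donor/acceptor rhodium carbenoid inserts its carbon (future C3) into one C–H bond of the flanking ring C–O–CH2–ring D group in a concerted, asynchronous step with hydride-transfer character, which creates the C2–C3 bond. The closest known reaction type is the dirhodium tetracarboxylate-catalysed intramolecular C–H insertion of 2-(benzyloxy)aryl diazoacetates to 2-aryl-2,3-dihydrobenzofuran-3-carboxylates. The one ring closed, O1–C2–C3–C3a–C7a, arises by 1,5-insertion through a five-membered transition state, that is by C–C bond formation at the ether carbon. C2 is controlled by the chiral ligand sphere, which picks one of the two enantiotopic benzylic hydrogens, whereas C3 emerges cis in 10 under kinetic control and is then corrected by DBU, which enolises only the acidic C3–H and returns the less crowded trans ester 11; β-elimination of the phenoxide is not expected because the C2–O1 bond lies close to the enolate plane. Site selectivity is required and is secured by the substrate: the reacting C–H is activated by both O1 and electron-rich ring D, it is the only one within five-ring reach, attack on the ether oxygen would need a four-membered ylide, and the OMe, OCH2Ph and CH2OTIPS hydrogens are out of intramolecular range. Low temperature in a non-coordinating solvent should keep carbene dimerisation and intermolecular insertion in check.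

Step 8
Reactants: 11 methyl (2S,3S)-trans-2-(BMP)-7-methoxy-5-(TIPS-oxymethyl)-2,3-dihydrobenzofuran-3-carboxylate
Product: 12 [(2S,3R)-2-(BMP)-7-methoxy-5-(TIPS-oxymethyl)-2,3-dihydrobenzofuran-3-yl]methanol
Conditions: LiAlH4, THF, 0 °C
Reagents that add atoms: none
Why: Hydride reduction of the ester, which is faster than any enolisation, so both stereocentres persist (the C3 descriptor changes from S to R only through CIP priorities).

Step 9
Reactants: 12 [(2S,3R)-2-(BMP)-7-methoxy-5-(TIPS-oxymethyl)-2,3-dihydrobenzofuran-3-yl]methanol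
Product: 13 (2S,3R)-2-(BMP)-7-methoxy-5-(TIPS-oxymethyl)-3-(Tr-oxymethyl)-2,3-dihydrobenzofuran
Conditions: TrCl, Et3N, DMAP (cat.), CH2Cl2, 40 °C
Reagents that add atoms: trityl chloride, ClC(c1ccccc1)(c1ccccc1)c1ccccc1
Why: Tritylation of a primary alcohol, giving an achiral ether that tolerates fluoride, strong base, peroxide and borane and leaves later in the same mild acid step as the acetonide.

Step 10
Reactants: 13 (2S,3R)-2-(BMP)-7-methoxy-5-(TIPS-oxymethyl)-3-(Tr-oxymethyl)-2,3-dihydrobenzofuran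
Product: 14 [(2S,3R)-2-(BMP)-7-methoxy-3-(Tr-oxymethyl)-2,3-dihydrobenzofuran-5-yl]methanol
Conditions: Bu4NF, THF, 0 → 23 °C
Reagents that add atoms: none
Why: Fluoride desilylation, orthogonal to trityl, benzyl and methyl ethers.

Step 11
Reactants: 14 [(2S,3R)-2-(BMP)-7-methoxy-3-(Tr-oxymethyl)-2,3-dihydrobenzofuran-5-yl]methanol
Product: 15 (2S,3R)-5-(bromomethyl)-2-(BMP)-7-methoxy-3-(Tr-oxymethyl)-2,3-dihydrobenzofuran
Conditions: CBr4, PPh3, 2,6-lutidine, CH2Cl2, 0 °C
Reagents that add atoms: carbon tetrabromide, BrC(Br)(Br)Br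
Why: Appel bromination under buffered, essentially neutral conditions that spare the trityl ether, the activated bromide being used at once.

Step 12
Reactants: 16 (R)-4-benzyl-1,3-oxazolidin-2-one; 17 methyl 4-chloro-4-oxobutanoate
Product: 18 methyl 4-[(4R)-4-benzyl-2-oxo-1,3-oxazolidin-3-yl]-4-oxobutanoate
Conditions: n-BuLi, THF, −78 °C; then 17
Reagents that add atoms: none
Why: N-acylation of the lithiated oxazolidinone by the acid chloride, which reacts far faster than the methyl ester.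

Step 13
Reactants: 18 methyl 4-[(4R)-4-benzyl-2-oxo-1,3-oxazolidin-3-yl]-4-oxobutanoate; 15 (2S,3R)-5-(bromomethyl)-2-(BMP)-7-methoxy-3-(Tr-oxymethyl)-2,3-dihydrobenzofuran
Product: 19 methyl (3R)-4-[(4R)-4-benzyl-2-oxo-1,3-oxazolidin-3-yl]-3-{[(2S,3R)-2-(BMP)-7-methoxy-3-(Tr-oxymethyl)-2,3-dihydrobenzofuran-5-yl]methyl}-4-oxobutanoate
Conditions: NaN(SiMe3)2, THF, −78 °C; then 15, −78 → −30 °C
Reagents that add atoms: none
Why: Evans asymmetric alkylation of a chiral succinate, in which the chelated Z sodium enolate forms at the more acidic imide α-CH2 and is benzylated on the face away from the auxiliary benzyl group, setting the future lactone Cβ as R.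

Step 14
Reactants: 19 methyl (3R)-4-[(4R)-4-benzyl-2-oxo-1,3-oxazolidin-3-yl]-3-{[(2S,3R)-2-(BMP)-7-methoxy-3-(Tr-oxymethyl)-2,3-dihydrobenzofuran-5-yl]methyl}-4-oxobutanoate
Product: 21 (2R)-2-{[(2S,3R)-2-(BMP)-7-methoxy-3-(Tr-oxymethyl)-2,3-dihydrobenzofuran-5-yl]methyl}-4-methoxy-4-oxobutanoic acid, via peroxy acid 20 (not isolated)
Conditions: LiOH, H2O2, THF/H2O, 0 °C; Na2SO3; 1 M HCl to pH 3
Reagents that add atoms: hydrogen peroxide, OO
Why: Hydroperoxide-mediated exocyclic cleavage of the imide, which at 0 °C is much faster than ester saponification and does not enolise the new stereocentre.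

Step 15
Reactants: 21 (2R)-2-{[(2S,3R)-2-(BMP)-7-methoxy-3-(Tr-oxymethyl)-2,3-dihydrobenzofuran-5-yl]methyl}-4-methoxy-4-oxobutanoic acid
Product: 23 (4R)-4-{[(2S,3R)-2-(BMP)-7-methoxy-3-(Tr-oxymethyl)-2,3-dihydrobenzofuran-5-yl]methyl}oxolan-2-one, via hydroxy ester 22 (not isolated)
Conditions: BH3·THF, THF, 0 → 23 °C; then DBU (cat.), CH2Cl2, 23 °C
Reagents that add atoms: none
Why: Chemoselective borane reduction of the acid beside the ester, followed by base-catalysed lactonisation of the γ-hydroxy ester, with the β-stereocentre not epimerisable.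

Step 16
Reactants: 8 methyl 2-[2-(BMB-oxy)-3-methoxy-5-(TIPS-oxymethyl)phenyl]acetate
Product: 24 2-[2-(BMB-oxy)-3-methoxy-5-(TIPS-oxymethyl)phenyl]acetic acid
Conditions: LiOH, THF/MeOH/H2O, 23 °C; 1 M HCl to pH 3, 0 °C
Reagents that add atoms: lithium hydroxide, [Li+].[OH-]
Why: Saponification of an unhindered methyl ester, to which the TIPS and benzyl-type ethers are inert.

Step 17
Reactants: 24 2-[2-(BMB-oxy)-3-methoxy-5-(TIPS-oxymethyl)phenyl]acetic acid; 25 (S)-4-benzyl-1,3-oxazolidin-2-one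
Product: 27 (4S)-4-benzyl-3-{2-[2-(BMB-oxy)-3-methoxy-5-(TIPS-oxymethyl)phenyl]acetyl}-1,3-oxazolidin-2-one, via mixed pivalic anhydride 26 (not isolated)
Conditions: t-BuCOCl, Et3N, THF, −20 °C; then LiCl, 25, −20 → 23 °C
Reagents that add atoms: pivaloyl chloride, CC(C)(C)C(=O)Cl (its atoms stay in 26 only)
Why: Mixed-anhydride N-acylation of the oxazolidinone, which attacks the less hindered aryl acetyl carbonyl.

Step 18
Reactants: 27 (4S)-4-benzyl-3-{2-[2-(BMB-oxy)-3-methoxy-5-(TIPS-oxymethyl)phenyl]acetyl}-1,3-oxazolidin-2-one; 28 4-benzyloxy-3-methoxybenzaldehyde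
Product: 29 (4S)-4-benzyl-3-{(2R,3S)-3-(BMP)-2-[2-(BMB-oxy)-3-methoxy-5-(TIPS-oxymethyl)phenyl]-3-(trimethylsilyloxy)propanoyl}-1,3-oxazolidin-2-one
Conditions: MgCl2 (20 mol %), Et3N, Me3SiCl, EtOAc, 23 °C
Reagents that add atoms: chlorotrimethylsilane, C[Si](C)(C)Cl
Why: Magnesium halide-catalysed direct anti-aldol of an N-acyloxazolidinone with a non-enolisable aromatic aldehyde, in which soft enolisation gives the chelated Z-enolate that adds through a boat-like transition state on the face away from the auxiliary benzyl group (sets C8'') with anti topicity (sets C7''), while Me3SiCl traps the aldolate, shuts off retro-aldol and releases the magnesium.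

Step 19
Reactants: 29 (4S)-4-benzyl-3-{(2R,3S)-3-(BMP)-2-[2-(BMB-oxy)-3-methoxy-5-(TIPS-oxymethyl)phenyl]-3-(trimethylsilyloxy)propanoyl}-1,3-oxazolidin-2-one
Product: 31 (1S,2S)-1-(BMP)-2-[2-(BMB-oxy)-3-methoxy-5-(TIPS-oxymethyl)phenyl]propane-1,3-diol, via silyl ether alcohol 30 (not isolated)
Conditions: LiBH4, MeOH (1 equiv), THF, 0 °C; then K2CO3 (cat.), MeOH, 23 °C
Reagents that add atoms: none
Why: Reductive removal of the auxiliary on the O-silylated adduct, so that no aldolate able to undergo retro-aldol is formed, followed by methanolysis of the labile trimethylsilyl ether.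

Step 20
Reactants: 31 (1S,2S)-1-(BMP)-2-[2-(BMB-oxy)-3-methoxy-5-(TIPS-oxymethyl)phenyl]propane-1,3-diol
Product: 32 (4S,5S)-4-(BMP)-5-[2-(BMB-oxy)-3-methoxy-5-(TIPS-oxymethyl)phenyl]-2,2-dimethyl-1,3-dioxane
Conditions: Me2C(OMe)2, PPTS (cat.), CH2Cl2, 23 °C
Reagents that add atoms: 2,2-dimethoxypropane, COC(C)(C)OC
Why: Acetonide formation by transacetalisation, in which the anti diol gives the trans-4,5-diequatorial dioxane, the more stable isomer, so no stereochemical drift is expected.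

Step 21
Reactants: 32 (4S,5S)-4-(BMP)-5-[2-(BMB-oxy)-3-methoxy-5-(TIPS-oxymethyl)phenyl]-2,2-dimethyl-1,3-dioxane
Product: 33 {3-[(4S,5S)-4-(BMP)-2,2-dimethyl-1,3-dioxan-5-yl]-4-(BMB-oxy)-5-methoxyphenyl}methanol
Conditions: Bu4NF, THF, 0 → 23 °C
Reagents that add atoms: none
Why: Fluoride desilylation, orthogonal to the acetonide and the benzyl-type ethers.

Step 22
Reactants: 33 {3-[(4S,5S)-4-(BMP)-2,2-dimethyl-1,3-dioxan-5-yl]-4-(BMB-oxy)-5-methoxyphenyl}methanol
Product: 34 (4S,5S)-4-(BMP)-5-[2-(BMB-oxy)-5-(bromomethyl)-3-methoxyphenyl]-2,2-dimethyl-1,3-dioxane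
Conditions: CBr4, PPh3, 2,6-lutidine, CH2Cl2, 0 °C
Reagents that add atoms: carbon tetrabromide, BrC(Br)(Br)Br
Why: Appel bromination, buffered so that the acetonide stays intact, the activated bromide being used at once.

Step 23
Reactants: 23 (4R)-4-{[(2S,3R)-2-(BMP)-7-methoxy-3-(Tr-oxymethyl)-2,3-dihydrobenzofuran-5-yl]methyl}oxolan-2-one; 34 (4S,5S)-4-(BMP)-5-[2-(BMB-oxy)-5-(bromomethyl)-3-methoxyphenyl]-2,2-dimethyl-1,3-dioxane
Product: 35 (3R,4R)-3-{3-[(4S,5S)-4-(BMP)-2,2-dimethyl-1,3-dioxan-5-yl]-4-(BMB-oxy)-5-methoxybenzyl}-4-{[(2S,3R)-2-(BMP)-7-methoxy-3-(Tr-oxymethyl)-2,3-dihydrobenzofuran-5-yl]methyl}oxolan-2-one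
Conditions: LiN(SiMe3)2, THF, −78 °C; then 34, DMPU, −78 → −40 °C
Reagents that add atoms: none
Why: Diastereoselective alkylation of a β-substituted butyrolactone enolate, in which the benzylic bromide approaches anti to the β-benzyl group and sets Cα as R (trans), which is also the thermodynamically preferred relation.

Step 24
Reactants: 35 (3R,4R)-3-{3-[(4S,5S)-4-(BMP)-2,2-dimethyl-1,3-dioxan-5-yl]-4-(BMB-oxy)-5-methoxybenzyl}-4-{[(2S,3R)-2-(BMP)-7-methoxy-3-(Tr-oxymethyl)-2,3-dihydrobenzofuran-5-yl]methyl}oxolan-2-one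
Product: 36 (3R,4R)-3-{4-(BMB-oxy)-3-[(1S,2S)-1-(BMP)-1,3-dihydroxypropan-2-yl]-5-methoxybenzyl}-4-{[(2S,3R)-2-(BMP)-3-(hydroxymethyl)-7-methoxy-2,3-dihydrobenzofuran-5-yl]methyl}oxolan-2-one
Conditions: AcOH/THF/H2O (4:1:1), 45 °C
Reagents that add atoms: none
Why: Mild acid hydrolysis of the acetonide and the trityl ether in one operation, run while all phenols are still capped so that neither a quinone methide at C7'' nor attack of the ring B phenol on C7'' can occur.

Step 25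
Reactants: 36 (3R,4R)-3-{4-(BMB-oxy)-3-[(1S,2S)-1-(BMP)-1,3-dihydroxypropan-2-yl]-5-methoxybenzyl}-4-{[(2S,3R)-2-(BMP)-3-(hydroxymethyl)-7-methoxy-2,3-dihydrobenzofuran-5-yl]methyl}oxolan-2-one
Product: 37 CNP0186558.2, (3R,4R)-3-{3-[(1S,2S)-1,3-dihydroxy-1-(4-hydroxy-3-methoxyphenyl)propan-2-yl]-4-hydroxy-5-methoxybenzyl}-4-{[(2S,3R)-2-(4-hydroxy-3-methoxyphenyl)-3-(hydroxymethyl)-7-methoxy-2,3-dihydrobenzofuran-5-yl]methyl}oxolan-2-one
Conditions: H2 (1 atm), Pd/C (10 %), EtOAc/EtOH, 23 °C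
Reagents that add atoms: none
Why: Hydrogenolysis of four primary aryl benzyl-type ether bonds (three O-benzyl groups and the ring B–O–CH2 link), which under neutral conditions at one atmosphere cleave much faster than the secondary benzylic C7''–OH and C2–O1 bonds.

Compound list
1 | 5-bromovanillin | COc1cc(C=O)cc(Br)c1O | starting material
2 | 4-benzyloxy-3-methoxybenzyl alcohol | COc1cc(CO)ccc1OCc1ccccc1 | starting material
3 | 3-bromo-4-(4-benzyloxy-3-methoxybenzyloxy)-5-methoxybenzaldehyde | COc1cc(C=O)cc(Br)c1OCc1ccc(OCc2ccccc2)c(OC)c1 | intermediate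
4 | [3-bromo-4-(4-benzyloxy-3-methoxybenzyloxy)-5-methoxyphenyl]methanol | COc1cc(CO)cc(Br)c1OCc1ccc(OCc2ccccc2)c(OC)c1 | intermediate
5 | TIPS ether of 4 | COc1cc(CO[Si](C(C)C)(C(C)C)C(C)C)cc(Br)c1OCc1ccc(OCc2ccccc2)c(OC)c1 | intermediate
6 | dimethyl malonate | COC(=O)CC(=O)OC | starting material
7 | dimethyl 2-[2-(4-benzyloxy-3-methoxybenzyloxy)-3-methoxy-5-(triisopropylsilyloxymethyl)phenyl]malonate | COC(=O)C(C(=O)OC)c1cc(CO[Si](C(C)C)(C(C)C)C(C)C)cc(OC)c1OCc1ccc(OCc2ccccc2)c(OC)c1 | intermediate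
8 | methyl 2-[2-(4-benzyloxy-3-methoxybenzyloxy)-3-methoxy-5-(triisopropylsilyloxymethyl)phenyl]acetate | COC(=O)Cc1cc(CO[Si](C(C)C)(C(C)C)C(C)C)cc(OC)c1OCc1ccc(OCc2ccccc2)c(OC)c1 | intermediate
9 | methyl 2-diazo-2-[2-(4-benzyloxy-3-methoxybenzyloxy)-3-methoxy-5-(triisopropylsilyloxymethyl)phenyl]acetate | COC(=O)C(=[N+]=[N-])c1cc(CO[Si](C(C)C)(C(C)C)C(C)C)cc(OC)c1OCc1ccc(OCc2ccccc2)c(OC)c1 | intermediate
10 | methyl (2S,3R)-cis-2-(4-benzyloxy-3-methoxyphenyl)-7-methoxy-5-(triisopropylsilyloxymethyl)-2,3-dihydrobenzofuran-3-carboxylate | CC(C)[Si](C(C)C)(C(C)C)OCc1cc(OC)c2c(c1)[C@@H](C(=O)OC)[C@@H](c1ccc(OCc3ccccc3)c(OC)c1)O2 | intermediate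
11 | methyl (2S,3S)-trans-2-(4-benzyloxy-3-methoxyphenyl)-7-methoxy-5-(triisopropylsilyloxymethyl)-2,3-dihydrobenzofuran-3-carboxylate | CC(C)[Si](C(C)C)(C(C)C)OCc1cc(OC)c2c(c1)[C@H](C(=O)OC)[C@@H](c1ccc(OCc3ccccc3)c(OC)c1)O2 | intermediate
12 | [(2S,3R)-2-(4-benzyloxy-3-methoxyphenyl)-7-methoxy-5-(triisopropylsilyloxymethyl)-2,3-dihydrobenzofuran-3-yl]methanol | CC(C)[Si](C(C)C)(C(C)C)OCc1cc(OC)c2c(c1)[C@H](CO)[C@@H](c1ccc(OCc3ccccc3)c(OC)c1)O2 | intermediate
13 | trityl ether of 12 | CC(C)[Si](C(C)C)(C(C)C)OCc1cc(OC)c2c(c1)[C@H](COC(c1ccccc1)(c1ccccc1)c1ccccc1)[C@@H](c1ccc(OCc3ccccc3)c(OC)c1)O2 | intermediate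
14 | [(2S,3R)-2-(4-benzyloxy-3-methoxyphenyl)-7-methoxy-3-(trityloxymethyl)-2,3-dihydrobenzofuran-5-yl]methanol | OCc1cc(OC)c2c(c1)[C@H](COC(c1ccccc1)(c1ccccc1)c1ccccc1)[C@@H](c1ccc(OCc3ccccc3)c(OC)c1)O2 | intermediate
15 | (2S,3R)-5-(bromomethyl)-2-(4-benzyloxy-3-methoxyphenyl)-7-methoxy-3-(trityloxymethyl)-2,3-dihydrobenzofuran | BrCc1cc(OC)c2c(c1)[C@H](COC(c1ccccc1)(c1ccccc1)c1ccccc1)[C@@H](c1ccc(OCc3ccccc3)c(OC)c1)O2 | intermediate
16 | (R)-4-benzyl-1,3-oxazolidin-2-one | O=C1N[C@H](Cc2ccccc2)CO1 | starting material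
17 | methyl 4-chloro-4-oxobutanoate | COC(=O)CCC(=O)Cl | starting material
18 | methyl 4-[(4R)-4-benzyl-2-oxo-1,3-oxazolidin-3-yl]-4-oxobutanoate | COC(=O)CCC(=O)N1[C@H](Cc2ccccc2)COC1=O | intermediate
19 | (3R)-alkylated succinyl imide | COC(=O)C[C@@H](Cc1cc(OC)c2c(c1)[C@H](COC(c1ccccc1)(c1ccccc1)c1ccccc1)[C@@H](c1ccc(OCc3ccccc3)c(OC)c1)O2)C(=O)N1[C@H](Cc2ccccc2)COC1=O | intermediate
20 | (2R)-peroxy acid from 19 | COC(=O)C[C@@H](Cc1cc(OC)c2c(c1)[C@H](COC(c1ccccc1)(c1ccccc1)c1ccccc1)[C@@H](c1ccc(OCc3ccccc3)c(OC)c1)O2)C(=O)OO | intermediate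
21 | (2R)-2-(arylmethyl)-4-methoxy-4-oxobutanoic acid | COC(=O)C[C@@H](Cc1cc(OC)c2c(c1)[C@H](COC(c1ccccc1)(c1ccccc1)c1ccccc1)[C@@H](c1ccc(OCc3ccccc3)c(OC)c1)O2)C(=O)O | intermediate
22 | methyl (3R)-3-(arylmethyl)-4-hydroxybutanoate | COC(=O)C[C@@H](Cc1cc(OC)c2c(c1)[C@H](COC(c1ccccc1)(c1ccccc1)c1ccccc1)[C@@H](c1ccc(OCc3ccccc3)c(OC)c1)O2)CO | intermediate
23 | (4R)-4-{[(2S,3R)-2-(4-benzyloxy-3-methoxyphenyl)-7-methoxy-3-(trityloxymethyl)-2,3-dihydrobenzofuran-5-yl]methyl}oxolan-2-one | O=C1C[C@@H](Cc2cc(OC)c3c(c2)[C@H](COC(c2ccccc2)(c2ccccc2)c2ccccc2)[C@@H](c2ccc(OCc4ccccc4)c(OC)c2)O3)CO1 | intermediate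
24 | 2-[2-(4-benzyloxy-3-methoxybenzyloxy)-3-methoxy-5-(triisopropylsilyloxymethyl)phenyl]acetic acid | OC(=O)Cc1cc(CO[Si](C(C)C)(C(C)C)C(C)C)cc(OC)c1OCc1ccc(OCc2ccccc2)c(OC)c1 | intermediate
25 | (S)-4-benzyl-1,3-oxazolidin-2-one | O=C1N[C@@H](Cc2ccccc2)CO1 | starting material
26 | mixed pivalic anhydride of 24 | CC(C)(C)C(=O)OC(=O)Cc1cc(CO[Si](C(C)C)(C(C)C)C(C)C)cc(OC)c1OCc1ccc(OCc2ccccc2)c(OC)c1 | intermediate
27 | (4S)-4-benzyl-3-(arylacetyl)-1,3-oxazolidin-2-one from 24 | O=C(Cc1cc(CO[Si](C(C)C)(C(C)C)C(C)C)cc(OC)c1OCc1ccc(OCc2ccccc2)c(OC)c1)N1[C@@H](Cc2ccccc2)COC1=O | intermediate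
28 | 4-benzyloxy-3-methoxybenzaldehyde | COc1cc(C=O)ccc1OCc1ccccc1 | starting material
29 | (2R,3S)-anti aldol adduct, O-trimethylsilyl ether, (4S)-imide | COc1cc([C@@H](O[Si](C)(C)C)[C@H](C(=O)N2[C@@H](Cc3ccccc3)COC2=O)c2cc(CO[Si](C(C)C)(C(C)C)C(C)C)cc(OC)c2OCc2ccc(OCc3ccccc3)c(OC)c2)ccc1OCc1ccccc1 | intermediate
30 | (2S,3S)-3-(4-benzyloxy-3-methoxyphenyl)-2-aryl-3-(trimethylsilyloxy)propan-1-ol | COc1cc([C@@H](O[Si](C)(C)C)[C@H](CO)c2cc(CO[Si](C(C)C)(C(C)C)C(C)C)cc(OC)c2OCc2ccc(OCc3ccccc3)c(OC)c2)ccc1OCc1ccccc1 | intermediate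
31 | (1S,2S)-1-(4-benzyloxy-3-methoxyphenyl)-2-[2-(4-benzyloxy-3-methoxybenzyloxy)-3-methoxy-5-(triisopropylsilyloxymethyl)phenyl]propane-1,3-diol | COc1cc([C@@H](O)[C@H](CO)c2cc(CO[Si](C(C)C)(C(C)C)C(C)C)cc(OC)c2OCc2ccc(OCc3ccccc3)c(OC)c2)ccc1OCc1ccccc1 | intermediate
32 | (4S,5S)-trans acetonide of 31 | COc1cc([C@H]2OC(C)(C)OC[C@@H]2c2cc(CO[Si](C(C)C)(C(C)C)C(C)C)cc(OC)c2OCc2ccc(OCc3ccccc3)c(OC)c2)ccc1OCc1ccccc1 | intermediate
33 | ring B benzylic alcohol, (4S,5S)-acetonide | COc1cc([C@H]2OC(C)(C)OC[C@@H]2c2cc(CO)cc(OC)c2OCc2ccc(OCc3ccccc3)c(OC)c2)ccc1OCc1ccccc1 | intermediate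
34 | ring B benzylic bromide, (4S,5S)-acetonide | COc1cc([C@H]2OC(C)(C)OC[C@@H]2c2cc(CBr)cc(OC)c2OCc2ccc(OCc3ccccc3)c(OC)c2)ccc1OCc1ccccc1 | intermediate
35 | fully protected (3R,4R)-trans-dibenzyl lactone | COc1cc([C@H]2OC(C)(C)OC[C@@H]2c2cc(C[C@H]3C(=O)OC[C@@H]3Cc3cc(OC)c4c(c3)[C@H](COC(c3ccccc3)(c3ccccc3)c3ccccc3)[C@@H](c3ccc(OCc5ccccc5)c(OC)c3)O4)cc(OC)c2OCc2ccc(OCc3ccccc3)c(OC)c2)ccc1OCc1ccccc1 | intermediate
36 | triol with all three phenols still protected | COc1cc([C@@H](O)[C@H](CO)c2cc(C[C@H]3C(=O)OC[C@@H]3Cc3cc(OC)c4c(c3)[C@H](CO)[C@@H](c3ccc(OCc5ccccc5)c(OC)c3)O4)cc(OC)c2OCc2ccc(OCc3ccccc3)c(OC)c2)ccc1OCc1ccccc1 | intermediate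
37 | CNP0186558.2 | COc1cc([C@@H](O)[C@H](CO)c2cc(C[C@H]3C(=O)OC[C@@H]3Cc3cc(OC)c4c(c3)[C@H](CO)[C@@H](c3ccc(O)c(OC)c3)O4)cc(OC)c2O)ccc1O | target

Total step count: 25. Longest linear sequence: 17 steps (1–11, 13–15, 23–25).

Steps most likely to fail

1) Step 7. The 7-methoxy group twists the ring C–O–CH2 bond out of the arene plane. The ligand pocket may then tell the two benzylic hydrogens apart less well, so enantiomeric purity could erode.
The fallback keeps the same C–H insertion but secures stereochemical purity through a covalently bound chiral ester instead of through the catalyst alone. It sets out from acid 24.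
- Esterification with (−)-menthol (DCC, DMAP) gives the menthyl aryl acetate F1.
- Diazo transfer (p-ABSA, DBU) gives the menthyl aryldiazoacetate F2.
- Insertion with the same dirhodium catalyst and DBU equilibration give the trans (2S,3S) menthyl ester F3.
- F3 is now a diastereomer of the unwanted (2R,3R) product and can be separated from it by crystallisation or chromatography.
- LiAlH4 reduction comes back to the route at alcohol 12.

2) Step 18. Soft enolisation of the hindered ortho-substituted aryl acetyl imide may be slow. The aldehyde face may be differentiated poorly (syn/anti leakage), and the doubly activated C8''–H may epimerise.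
The fallback sets the stereodiad by a stereospecific syn hydroboration instead of an aldol. It sets out from acid 24 and aldehyde 28.
- Perkin condensation (Ac2O, Et3N, 110 °C) gives the (E)-2,3-diarylacrylic acid F4, with the two aryl groups cis.
- BH3·THF at 0 °C reduces the acid much faster than it touches the hindered alkene and gives the (E)-2,3-diarylallyl alcohol F5.
- Hydroboration follows with excess monoisopinocampheylborane derived from (−)-α-pinene. Boron goes to the less substituted C7'', away from the allylic oxygen.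
- Oxidation (NaBO3·4H2O) delivers H and OH syn across the E-alkene, which corresponds to the anti diol.
- The route is rejoined at diol 31.

3) Step 23. C-alkylation may be slower than ionisation or self-condensation of the activated ring B benzylic bromide. Proton transfer between product and enolate may lead to double alkylation.
The fallback uses a carbonyl addition instead of a substitution. It sets out from alcohol 33 and lactone 23.
- MnO2 oxidation of 33 gives the ring B aldehyde F6.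
- The lithium enolate of 23 adds to it to give the aldol adduct F7, as a mixture at the new carbinol.
- Acetylation (Ac2O, DMAP) gives the acetate F8.
- DBU eliminates it to the (E)-benzylidene lactone F9.
- Conjugate reduction (NaBH4, NiCl2·6H2O, MeOH/THF, 0 °C) and DBU equilibration to the more stable trans lactone come back to the route at 35.

Further compounds
F1 | step 7 | (1R,2S,5R)-menthyl 2-[2-(4-benzyloxy-3-methoxybenzyloxy)-3-methoxy-5-(triisopropylsilyloxymethyl)phenyl]acetate | CC(C)[C@@H]1CC[C@@H](C)C[C@H]1OC(=O)Cc1cc(CO[Si](C(C)C)(C(C)C)C(C)C)cc(OC)c1OCc1ccc(OCc2ccccc2)c(OC)c1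
F2 | step 7 | (1R,2S,5R)-menthyl 2-diazo-2-[2-(4-benzyloxy-3-methoxybenzyloxy)-3-methoxy-5-(triisopropylsilyloxymethyl)phenyl]acetate | CC(C)[C@@H]1CC[C@@H](C)C[C@H]1OC(=O)C(=[N+]=[N-])c1cc(CO[Si](C(C)C)(C(C)C)C(C)C)cc(OC)c1OCc1ccc(OCc2ccccc2)c(OC)c1
F3 | step 7 | (1R,2S,5R)-menthyl (2S,3S)-trans-2-(4-benzyloxy-3-methoxyphenyl)-7-methoxy-5-(triisopropylsilyloxymethyl)-2,3-dihydrobenzofuran-3-carboxylate | CC(C)[Si](C(C)C)(C(C)C)OCc1cc(OC)c2c(c1)[C@H](C(=O)O[C@@H]1C[C@H](C)CC[C@H]1C(C)C)[C@@H](c1ccc(OCc3ccccc3)c(OC)c1)O2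
F4 | step 18 | (E)-3-(4-benzyloxy-3-methoxyphenyl)-2-[2-(4-benzyloxy-3-methoxybenzyloxy)-3-methoxy-5-(triisopropylsilyloxymethyl)phenyl]prop-2-enoic acid | OC(=O)/C(c1cc(CO[Si](C(C)C)(C(C)C)C(C)C)cc(OC)c1OCc1ccc(OCc2ccccc2)c(OC)c1)=C/c1ccc(OCc2ccccc2)c(OC)c1
F5 | step 18 | (E)-3-(4-benzyloxy-3-methoxyphenyl)-2-[2-(4-benzyloxy-3-methoxybenzyloxy)-3-methoxy-5-(triisopropylsilyloxymethyl)phenyl]prop-2-en-1-ol | OC/C(c1cc(CO[Si](C(C)C)(C(C)C)C(C)C)cc(OC)c1OCc1ccc(OCc2ccccc2)c(OC)c1)=C/c1ccc(OCc2ccccc2)c(OC)c1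
F6 | step 23 | 3-[(4S,5S)-4-(4-benzyloxy-3-methoxyphenyl)-2,2-dimethyl-1,3-dioxan-5-yl]-4-(4-benzyloxy-3-methoxybenzyloxy)-5-methoxybenzaldehyde | COc1cc([C@H]2OC(C)(C)OC[C@@H]2c2cc(C=O)cc(OC)c2OCc2ccc(OCc3ccccc3)c(OC)c2)ccc1OCc1ccccc1
F7 | step 23 | trans aldol adduct of 23 and F6 (both carbinol epimers) | COc1cc([C@H]2OC(C)(C)OC[C@@H]2c2cc(C(O)[C@H]3C(=O)OC[C@@H]3Cc3cc(OC)c4c(c3)[C@H](COC(c3ccccc3)(c3ccccc3)c3ccccc3)[C@@H](c3ccc(OCc5ccccc5)c(OC)c3)O4)cc(OC)c2OCc2ccc(OCc3ccccc3)c(OC)c2)ccc1OCc1ccccc1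
F8 | step 23 | acetate of F7 | COc1cc([C@H]2OC(C)(C)OC[C@@H]2c2cc(C(OC(C)=O)[C@H]3C(=O)OC[C@@H]3Cc3cc(OC)c4c(c3)[C@H](COC(c3ccccc3)(c3ccccc3)c3ccccc3)[C@@H](c3ccc(OCc5ccccc5)c(OC)c3)O4)cc(OC)c2OCc2ccc(OCc3ccccc3)c(OC)c2)ccc1OCc1ccccc1
F9 | step 23 | (E,4R)-α-benzylidene lactone | COc1cc([C@H]2OC(C)(C)OC[C@@H]2c2cc(/C=C3/C(=O)OC[C@@H]3Cc3cc(OC)c4c(c3)[C@H](COC(c3ccccc3)(c3ccccc3)c3ccccc3)[C@@H](c3ccc(OCc5ccccc5)c(OC)c3)O4)cc(OC)c2OCc2ccc(OCc3ccccc3)c(OC)c2)ccc1OCc1ccccc1
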